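**Assumption:** the target SMILES has no descriptor for the C8–C6' biaryl axis, so the racemate is the goal and no step controls the axis.

## Analysis of the target

Target 27 is an unsymmetrical 8,6'-bicoumarin. Two 4-methoxy-5-methylcoumarin units are joined from C8 of unit A (benzene ring A with pyranone A, plain locants) to C6' of unit B (benzene ring B with pyranone B, primed locants). Unit A carries a methyl ether at C7 and unit B a free phenol at C7', so three methyl ethers must be told apart from one hydroxyl. There is no stereocentre. The only stereogenic element is the C8–C6' axis, flanked by four ortho substituents (7-OMe, ring oxygen O1 on C8a, 5'-Me, 7'-OH). The sensitive groups are the two lactones, the two vinylogous methyl carbonates at C4 and C4' (open to hydroxide, to alkoxide exchange and to hot aqueous acid), the free phenol, and the coumarin chromophores, which photodimerise. The difficulty lies in the fourfold ortho-substituted aryl–aryl bond between two electron-rich rings and in the peri crowding of 4-OMe against 5-Me in both units. The strategy rests on ring B. It is pentasubstituted, with oxygens in a meta relation on C7' and C8a', hydrogen on C8', and the methyl group (C5') and the aryl group (C6') on neighbouring carbons. That is the pattern a 3-methyl-4-arylvinylketene and a terminal alkynyl ether produce in one annulation, so ring B can be grown on a finished unit A and the biaryl bond need never be made by coupling.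

## Retrosynthetic reasoning

**O4'–CH3.** The last bond cut is the methyl ether of unit B, 27 back to diol 26. The 4'-hydroxyl of 26 is a vinylogous carboxylic acid and the 7'-hydroxyl is a hindered phenol, so the forward step only has to exploit this difference. Placing it last keeps the endgame free of protecting groups, and the same reaction would restore the C4 methyl ether of unit A if an earlier acidic step had cleaved it.

**Pyranone B.** O1'–C2' and C2'–C3' are cut to give the ortho-hydroxyacetophenone 25 and a one-carbon carbonate unit. The C4a'–acetyl bond is then cut to give resorcinol 23. The forward acylation must go to C4a' (para to the 7'-hydroxyl, ortho to the 8a'-hydroxyl) and not to C8' between the two hydroxyls. Ring A is by then a deactivated coumarin and does not compete. Removing the silyl group leads back to 22.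

**Ring B (key disconnection).** C7'–C8', C8a'–C4a' and C6'–C7' are cut, which takes 22 back to acid chloride 13 and ynol ether 18. These are the three bonds that a [2+2] addition, a 4-pi opening and a 6-pi closure form in one operation. The gain is that the crowded C8–C6' bond becomes the ordinary CH2–C8 bond of 13. The ketene carbon ends as C7' with the free hydroxyl the target needs, and the silyl ether marks O8a' as the future lactone oxygen. The forward reaction has to form the ketene by loss of the benzylic hydrogen and trap it with 18 in the right orientation.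

**Ynol ether.** 18 is cut at O–Si and at the ynolate, back to isoxazole 14 and silyl triflate 15. A ring fragmentation delivers the parent ynolate 17 without excess base.

**Side chain.** 13 comes from acid 12 and this from tert-butyl ester 11; the tert-butyl group is chosen so that no hydroxide ever meets the lactone or the C4 enol ether. The C=C bond of 11 is cut to ketone 9 and phosphonate 10, and 9 comes from the terminal alkene 8 by oxidation.

**Unit A.** The two O–methyl bonds of 8 lead to diol 7. Pyranone A (O1–C2, C2–C3) is cut to acetophenone 6 and a carbonate unit. The C3–allyl bond of 6 (the later C8–CH2 bond) is cut by a [3,3] shift to allyl ether 5, which comes from 3 and 4. The chelated ortho-hydroxy ketone is what sends the allyl group between the two oxygens. Ketone 3 comes from 1 by C-acylation.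

## Alternatives that were turned down

**Alternative 1: both pyranones from a biaryl bis(salicylate).** The disconnection cuts O1–C2 and C3–C4 in unit A and O1'–C2' and C3'–C4' in unit B. This leads to dimethyl 3-[6-benzyloxy-4-hydroxy-3-methoxycarbonyl-2-methylphenyl]-type bis(salicylate) A2 and two equivalents of ketenylidenetriphenylphosphorane A3. In the forward step each ortho hydroxyl of A2 adds to the ketene carbon of A3, and each acyl ylide olefinates the neighbouring ester carbonyl. The ester methoxy groups stay as the C4 and C4' methyl ethers, giving the 7'-O-benzyl ether A1, and hydrogenolysis then frees the phenol.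
- For: both 4-methoxypyranones form in one neutral operation, with no acylation regiochemistry on ring B and no late selective methylation.
- Against: A2 already contains the fourfold ortho-substituted C8–C6' bond. It would have to be made by coupling two hindered, electron-rich benzoate halves, each with a regiodefined coupling handle and three differentiated oxygens. The intramolecular Wittig reaction on an ester carbonyl next to an ortho methyl group is slow and must succeed twice on one molecule.
- Comparison: on the endgame Alternative 1 is stronger (two steps after the key step instead of four, no selectivity question). The chosen strategy offers in its place a biaryl bond that starts as a CH2–aryl bond from a sigmatropic shift, and a ring A taken intact from 1.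

**Alternative 2: ring A by Diels–Alder reaction.** The disconnection cuts C5–C6 and C4a–C8a of ring A. This leads to 2-[2,4-bis(benzyloxy)-6-methylphenyl]-1-methoxy-1,3-bis(trimethylsilyloxy)buta-1,3-diene A5 and methyl but-2-ynoate A6. The forward cycloaddition, followed by loss of the alkoxy group from the acetal carbon, aromatises to methyl 3-[2,4-bis(benzyloxy)-6-methylphenyl]-2,4-dihydroxy-6-methylbenzoate A4.
- For: diene polarity puts the ester carbon (the future C4) next to the C8a hydroxyl during ring formation. Ring A therefore needs no later acylation, which is better than what the chosen route does for ring B. No aryl–aryl coupling is needed.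
- Against: the diene carries a di-ortho-substituted aryl group on C2, which crowds the s-cis conformer. A6 is a beta-substituted, sluggish dienophile and needs temperatures at which such silyl ketene acetals are fragile. Afterwards the C7 and C8a hydroxyls of A4 must be told apart, two benzyl ethers removed, and all of pyranone B (acylation, closure, methylation) still built.
- Comparison: the key step is spent on ring A, which the chosen route gets from 1 at no cost. The chosen strategy builds the ring whose two oxygens must differ, and delivers them already different (hydroxyl and silyl ether).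

**Alternative 3: ring A from a cyclobutenone and an aryl ynol ether.** The disconnection cuts C8–C8a and C6–C7 (C4a–C8a is re-formed). This leads to 3-methylcyclobut-2-en-1-one A9 and [2,4-bis(benzyloxy)-6-methylphenyl]ethynyl triisopropylsilyl ether A8. In the forward step A9 opens thermally to its vinylketene, which adds A8 and rearranges by 4-pi opening and 6-pi closure to 2-[2,4-bis(benzyloxy)-6-methylphenyl]-5-methyl-3-(triisopropylsilyloxy)phenol A7.
- For: this is the base-free, salt-free form of the benzannulation, with the ketene released slowly. There is no question of where a proton is removed, which is a real advantage over the chosen key step.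
- Against: the nucleophilic alkyne carbon of A8 bears a di-ortho-substituted aryl group, so the first bond forms at a crowded centre. A8 and the volatile A9 each need several steps. A7 lacks C4, so ring A must be C-acylated later in competition with the equally electron-rich ring B, and ring B then needs the same treatment.
- Comparison: Alternative 3 has the better precedent for ketene generation. The chosen strategy offers electronic discrimination instead: when ring B is acylated, ring A is a finished, deactivated coumarin, and only one ring is built from acyclic carbons.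

Key step: step 11

## Route

Step 1
Reactants: 1 orcinol (5-methylbenzene-1,3-diol)
Product: 3 1-(2,4-dihydroxy-6-methylphenyl)ethan-1-one, via ketiminium chloride 2 (not isolated)
Conditions: MeCN, ZnCl2, HCl (g), Et2O, 0 °C; then H2O, 100 °C
Reagents that add atoms: acetonitrile (CC#N); water (O)
Why: Hoesch acylation; the imidoyl electrophile attacks the ring carbon para to one hydroxyl and ortho to the other (next to the methyl group), the usual site for this ring, and water hydrolyses the ketiminium salt 2 to the ketone.

Step 2
Reactants: 3 1-(2,4-dihydroxy-6-methylphenyl)ethan-1-one; 4 allyl bromide (3-bromoprop-1-ene)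
Product: 5 1-[2-hydroxy-6-methyl-4-(prop-2-enyloxy)phenyl]ethan-1-one
Conditions: K2CO3, acetone, 56 °C
Reagents that add atoms: none
Why: Williamson etherification; the 2-hydroxyl is hydrogen-bonded to the ketone and stays free, so only the 4-hydroxyl is allylated.

Step 3
Reactants: 5 1-[2-hydroxy-6-methyl-4-(prop-2-enyloxy)phenyl]ethan-1-one
Product: 6 1-[2,4-dihydroxy-6-methyl-3-(prop-2-enyl)phenyl]ethan-1-one
Conditions: PhNEt2, 195 °C
Reagents that add atoms: none
Why: Aromatic Claisen rearrangement; bond fixation by the chelated ortho-hydroxy ketone directs the [3,3] shift to C3 between the two oxygens (the later C8), as is usual for 4-allyloxy-2-hydroxyacetophenones, and not to C5 next to the methyl group.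

Step 4
Reactants: 6 1-[2,4-dihydroxy-6-methyl-3-(prop-2-enyl)phenyl]ethan-1-one
Product: 7 4,7-dihydroxy-5-methyl-8-(prop-2-enyl)-2H-chromen-2-one
Conditions: NaH (5 equiv), (EtO)2CO, toluene, 110 °C; then aq. HCl
Reagents that add atoms: diethyl carbonate (CCOC(=O)OCC)
Why: Claisen condensation of the methyl ketone enolate with the carbonate and lactonisation onto the ortho phenoxide, the standard 4-hydroxycoumarin synthesis; excess NaH carries both phenols as phenoxides, so no protecting group is needed.

Step 5
Reactants: 7 4,7-dihydroxy-5-methyl-8-(prop-2-enyl)-2H-chromen-2-one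
Product: 8 4,7-dimethoxy-5-methyl-8-(prop-2-enyl)-2H-chromen-2-one
Conditions: Me2SO4 (2.5 equiv), K2CO3, acetone, 56 °C
Reagents that add atoms: dimethyl sulfate (COS(=O)(=O)OC)
Why: O-Methylation of the 7-phenoxide and of the ambident 4-oxide by the hard sulfate electrophile; unit A needs both ethers, so one operation serves, and the 4-methoxycoumarin is the expected main O-alkylation product.

Step 6
Reactants: 8 4,7-dimethoxy-5-methyl-8-(prop-2-enyl)-2H-chromen-2-one
Product: 9 4,7-dimethoxy-5-methyl-8-(2-oxopropyl)-2H-chromen-2-one
Conditions: PdCl2 (10 mol %), CuCl, O2 (1 atm), DMF/H2O (7:1), 25 °C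
Reagents that add atoms: water (O)
Why: Tsuji–Wacker oxidation; Markovnikov hydroxypalladation of the terminal alkene by divalent palladium gives the methyl ketone, and the conjugated trisubstituted C3=C4 bond of the coumarin does not take part.

Step 7
Reactants: 9 4,7-dimethoxy-5-methyl-8-(2-oxopropyl)-2H-chromen-2-one; 10 tert-butyl 2-(diethoxyphosphoryl)acetate
Product: 11 tert-butyl (E)-4-(4,7-dimethoxy-5-methyl-2-oxo-2H-chromen-8-yl)-3-methylbut-2-enoate
Conditions: NaH, THF, 0 to 65 °C
Reagents that add atoms: none
Why: Horner–Wadsworth–Emmons olefination of the methyl ketone with the preformed phosphonate anion, expected to favour the E isomer (arylmethyl group trans to the ester), which is separated; the geometry of this bond is lost in step 11, so a minor isomer would not change the outcome.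

Step 8
Reactants: 11 tert-butyl (E)-4-(4,7-dimethoxy-5-methyl-2-oxo-2H-chromen-8-yl)-3-methylbut-2-enoate
Product: 12 (E)-4-(4,7-dimethoxy-5-methyl-2-oxo-2H-chromen-8-yl)-3-methylbut-2-enoic acid
Conditions: CF3CO2H, CH2Cl2, 25 °C
Reagents that add atoms: none
Why: Acidolysis of the tert-butyl ester by loss of the tert-butyl cation; no hydroxide is used, so the lactone and the C4 enol ether are not touched.

Step 9
Reactants: 12 (E)-4-(4,7-dimethoxy-5-methyl-2-oxo-2H-chromen-8-yl)-3-methylbut-2-enoic acid
Product: 13 (E)-4-(4,7-dimethoxy-5-methyl-2-oxo-2H-chromen-8-yl)-3-methylbut-2-enoyl chloride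
Conditions: (COCl)2, DMF (cat.), CH2Cl2, 0 to 25 °C
Reagents that add atoms: oxalyl chloride (O=C(Cl)C(Cl)=O)
Why: Acid chloride formation through the Vilsmeier-type chloroiminium catalyst; volatile by-products are removed in vacuum and 13 is used at once.

Step 10
Reactants: 14 3-phenylisoxazole; 15 triisopropylsilyl trifluoromethanesulfonate
Product: 18 (triisopropylsilyloxy)acetylene, via 5-lithio-3-phenylisoxazole 16 (not isolated), via lithium ethynolate 17 (not isolated)
Conditions: n-BuLi (1.0 equiv), THF, −78 to −20 °C; then 15, −78 to 0 °C
Reagents that add atoms: none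
Why: C5–H is the acidic site of a 3-arylisoxazole; the 5-lithio compound 16 undergoes cycloreversion (cleavage of N–O and C3–C4) to the nitrile and the parent ynolate 17, the established ynolate generation from 5-lithioisoxazoles. The hard, bulky silyl triflate is expected to silylate the ynolate on oxygen, as bulky silyl electrophiles do with ynolates.

Step 11
Reactants: 13 (E)-4-(4,7-dimethoxy-5-methyl-2-oxo-2H-chromen-8-yl)-3-methylbut-2-enoyl chloride; 18 (triisopropylsilyloxy)acetylene
Product: 22 8-[2-hydroxy-6-methyl-4-(triisopropylsilyloxy)phenyl]-4,7-dimethoxy-5-methyl-2H-chromen-2-one (racemic), via vinylketene 19 (not isolated), via alkenylcyclobutenone 20 (not isolated), via dienylketene 21 (not isolated)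
Conditions: 18 (2.5 equiv), Et3N (1.5 equiv), toluene, 25–40 °C, slow addition of 13; then 100 °C
Reagents that add atoms: none
Why: Et3N removes the doubly activated benzylic gamma-hydrogen of 13 in a 1,4-dehydrochlorination and gives vinylketene 19, the same ketene that a Z isomer or a deconjugated isomer of 13 would give. The unsubstituted, nucleophilic carbon of 18 attacks the ketene carbonyl carbon, and the [2+2] cycloaddition closes cyclobutenone 20 (C7'–C8' and C8a'–C4a'). On heating, 20 opens by 4-pi electrocyclic cleavage to dienylketene 21, whose thermal disrotatory 6-pi electrocyclisation forms C6'–C7' and closes benzene ring B; enolisation of the cyclohexadienone gives the phenol. The closest known reaction type is the Danheiser benzannulation of vinylketenes with silyloxyalkynes, with the ketene made here by the equally established amine dehydrohalogenation of an unsaturated acid chloride instead of by cyclobutenone opening. No stereocentre is formed, and the biaryl axis arises without control, so 22 is racemic. Two selectivities are needed: the site of deprotonation, which relies on the higher acidity of the benzylic CH2 over the C3 methyl group, and the orientation of 18, fixed by its polarity so that oxygen ends meta to the new hydroxyl. Ketene dimerisation and O-acylation of 22 are held back by adding 13 slowly to excess 18 at low temperature and heating only when 13 is consumed.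

Step 12
Reactants: 22 8-[2-hydroxy-6-methyl-4-(triisopropylsilyloxy)phenyl]-4,7-dimethoxy-5-methyl-2H-chromen-2-one
Product: 23 8-(2,4-dihydroxy-6-methylphenyl)-4,7-dimethoxy-5-methyl-2H-chromen-2-one
Conditions: Bu4NF, AcOH, THF, 0 °C
Reagents that add atoms: none
Why: Fluoride cleavage of the aryl silyl ether, driven by the Si–F bond; acetic acid buffers the medium so that no basic fluoride or phenoxide attacks the lactone or the C4 enol ether.

Step 13
Reactants: 23 8-(2,4-dihydroxy-6-methylphenyl)-4,7-dimethoxy-5-methyl-2H-chromen-2-one
Product: 25 8-(3-acetyl-4,6-dihydroxy-2-methylphenyl)-4,7-dimethoxy-5-methyl-2H-chromen-2-one, via ketiminium chloride 24 (not isolated)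
Conditions: MeCN, ZnCl2, HCl (g), Et2O/EtOAc, 0 °C; then H2O, 80 °C
Reagents that add atoms: acetonitrile (CC#N); water (O)
Why: Hoesch acylation; as in step 1 the mild electrophile is expected at C4a' (para to the 7'-hydroxyl, ortho to the 8a'-hydroxyl) rather than at C8' between the hydroxyls, and it reacts only with the dihydroxy ring, not with the deactivated coumarin ring A. If the C4 methyl ether of unit A were partly hydrolysed here, step 15 would restore it.

Step 14
Reactants: 25 8-(3-acetyl-4,6-dihydroxy-2-methylphenyl)-4,7-dimethoxy-5-methyl-2H-chromen-2-one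
Product: 26 8-(4,7-dihydroxy-5-methyl-2-oxo-2H-chromen-6-yl)-4,7-dimethoxy-5-methyl-2H-chromen-2-one
Conditions: NaH (5 equiv), (MeO)2CO, toluene, 90 °C; then aq. HCl
Reagents that add atoms: dimethyl carbonate (COC(=O)OC)
Why: Same Claisen condensation and lactonisation as in step 4, here closing pyranone B onto O8a'. Dimethyl rather than diethyl carbonate is used so that the alkoxide set free is methoxide: exchange at the C4 methyl ether of unit A is then degenerate, and a transiently opened lactone of unit A re-closes on acidification.

Step 15
Reactants: 26 8-(4,7-dihydroxy-5-methyl-2-oxo-2H-chromen-6-yl)-4,7-dimethoxy-5-methyl-2H-chromen-2-one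
Product: 27 8-(7-hydroxy-4-methoxy-5-methyl-2-oxo-2H-chromen-6-yl)-4,7-dimethoxy-5-methyl-2H-chromen-2-one
Conditions: MeOH, H2SO4, 65 °C
Reagents that add atoms: methanol (CO)
Why: Fischer-type etherification; the 4'-hydroxyl is a vinylogous carboxylic acid and is converted to its methyl ether by acid-catalysed addition–elimination, whereas the phenolic 7'-hydroxyl cannot react this way. Exchange at the C4 methyl ether of unit A is degenerate in methanol.

## Compound list

1 | orcinol (5-methylbenzene-1,3-diol) | Cc1cc(O)cc(O)c1 | starting material
2 | 1-(2,4-dihydroxy-6-methylphenyl)ethan-1-iminium chloride | CC(=[NH2+])c1c(C)cc(O)cc1O.[Cl-] | intermediate (not isolated)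
3 | 1-(2,4-dihydroxy-6-methylphenyl)ethan-1-one | CC(=O)c1c(C)cc(O)cc1O | intermediate
4 | allyl bromide (3-bromoprop-1-ene) | C=CCBr | starting material
5 | 1-[2-hydroxy-6-methyl-4-(prop-2-enyloxy)phenyl]ethan-1-one | CC(=O)c1c(C)cc(OCC=C)cc1O | intermediate
6 | 1-[2,4-dihydroxy-6-methyl-3-(prop-2-enyl)phenyl]ethan-1-one | CC(=O)c1c(C)cc(O)c(CC=C)c1O | intermediate
7 | 4,7-dihydroxy-5-methyl-8-(prop-2-enyl)-2H-chromen-2-one | C=CCc1c(O)cc(C)c2c(O)cc(=O)oc12 | intermediate
8 | 4,7-dimethoxy-5-methyl-8-(prop-2-enyl)-2H-chromen-2-one | C=CCc1c(OC)cc(C)c2c(OC)cc(=O)oc12 | intermediate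
9 | 4,7-dimethoxy-5-methyl-8-(2-oxopropyl)-2H-chromen-2-one | CC(=O)Cc1c(OC)cc(C)c2c(OC)cc(=O)oc12 | intermediate
10 | tert-butyl 2-(diethoxyphosphoryl)acetate | CCOP(=O)(CC(=O)OC(C)(C)C)OCC | starting material
11 | tert-butyl (E)-4-(4,7-dimethoxy-5-methyl-2-oxo-2H-chromen-8-yl)-3-methylbut-2-enoate | COc1cc(C)c2c(OC)cc(=O)oc2c1C/C(C)=C/C(=O)OC(C)(C)C | intermediate
12 | (E)-4-(4,7-dimethoxy-5-methyl-2-oxo-2H-chromen-8-yl)-3-methylbut-2-enoic acid | COc1cc(C)c2c(OC)cc(=O)oc2c1C/C(C)=C/C(=O)O | intermediate
13 | (E)-4-(4,7-dimethoxy-5-methyl-2-oxo-2H-chromen-8-yl)-3-methylbut-2-enoyl chloride | COc1cc(C)c2c(OC)cc(=O)oc2c1C/C(C)=C/C(Cl)=O | intermediate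
14 | 3-phenylisoxazole | c1ccc(cc1)-c1ccon1 | starting material
15 | triisopropylsilyl trifluoromethanesulfonate | CC(C)[Si](OS(=O)(=O)C(F)(F)F)(C(C)C)C(C)C | starting material
16 | 5-lithio-3-phenylisoxazole | [Li]c1cc(-c2ccccc2)no1 | intermediate (not isolated)
17 | lithium ethynolate | [Li+].[O-]C#C | intermediate (not isolated)
18 | (triisopropylsilyloxy)acetylene | C#CO[Si](C(C)C)(C(C)C)C(C)C | intermediate
19 | (E)-4-(4,7-dimethoxy-5-methyl-2-oxo-2H-chromen-8-yl)-3-methylbuta-1,3-dien-1-one (vinylketene) | COc1cc(C)c2c(OC)cc(=O)oc2c1/C=C(\C)C=C=O | intermediate (not isolated)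
20 | 4-[(E)-1-(4,7-dimethoxy-5-methyl-2-oxo-2H-chromen-8-yl)prop-1-en-2-yl]-3-(triisopropylsilyloxy)cyclobut-2-en-1-one (racemic) | COc1cc(C)c2c(OC)cc(=O)oc2c1/C=C(\C)C1C(=O)C=C1O[Si](C(C)C)(C(C)C)C(C)C | intermediate (not isolated)
21 | (3E,5E)-6-(4,7-dimethoxy-5-methyl-2-oxo-2H-chromen-8-yl)-5-methyl-3-(triisopropylsilyloxy)hexa-1,3,5-trien-1-one (dienylketene) | COc1cc(C)c2c(OC)cc(=O)oc2c1/C=C(\C)/C=C(\C=C=O)O[Si](C(C)C)(C(C)C)C(C)C | intermediate (not isolated)
22 | 8-[2-hydroxy-6-methyl-4-(triisopropylsilyloxy)phenyl]-4,7-dimethoxy-5-methyl-2H-chromen-2-one (racemic) | COc1cc(C)c2c(OC)cc(=O)oc2c1-c1c(O)cc(O[Si](C(C)C)(C(C)C)C(C)C)cc1C | intermediate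
23 | 8-(2,4-dihydroxy-6-methylphenyl)-4,7-dimethoxy-5-methyl-2H-chromen-2-one | COc1cc(C)c2c(OC)cc(=O)oc2c1-c1c(O)cc(O)cc1C | intermediate
24 | 8-[4,6-dihydroxy-3-(1-iminioethyl)-2-methylphenyl]-4,7-dimethoxy-5-methyl-2H-chromen-2-one chloride | COc1cc(C)c2c(OC)cc(=O)oc2c1-c1c(O)cc(O)c(C(C)=[NH2+])c1C.[Cl-] | intermediate (not isolated)
25 | 8-(3-acetyl-4,6-dihydroxy-2-methylphenyl)-4,7-dimethoxy-5-methyl-2H-chromen-2-one | COc1cc(C)c2c(OC)cc(=O)oc2c1-c1c(O)cc(O)c(C(C)=O)c1C | intermediate
26 | 8-(4,7-dihydroxy-5-methyl-2-oxo-2H-chromen-6-yl)-4,7-dimethoxy-5-methyl-2H-chromen-2-one | COc1cc(C)c2c(OC)cc(=O)oc2c1-c1c(O)cc2oc(=O)cc(O)c2c1C | intermediate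
27 | 8-(7-hydroxy-4-methoxy-5-methyl-2-oxo-2H-chromen-6-yl)-4,7-dimethoxy-5-methyl-2H-chromen-2-one (racemic) | COc1cc(C)c2c(OC)cc(=O)oc2c1-c1c(O)cc2oc(=O)cc(OC)c2c1C | target

## Step count and least certain steps

Total step count: 15 (14 in the main line and one for the alkyne partner 18). Longest linear sequence: 14 steps (steps 1–9 and 11–15).

**Step 11 (key step).** The base may remove a hydrogen from the C3 methyl group instead of the benzylic CH2, because the aryl group is twisted by its two ortho substituents and stabilises the benzylic anion less than a flat aryl group would. That would lead to a benzyl-substituted ring instead of the biaryl. The ketene may also be lost by dimerisation, and 18 may be protonated by the ammonium salt. The fallback sets out from 8 and returns at 22. It makes the same vinylketene 19 by plain 1,2-dehydrochlorination of a beta,gamma-unsaturated acid chloride, which can eliminate in only one way. The allyl group of 8 is moved into conjugation with PdCl2(MeCN)2 (cat.) in toluene to give (E)-4,7-dimethoxy-5-methyl-8-(prop-1-enyl)-2H-chromen-2-one F1. Lemieux–Johnson cleavage (OsO4 cat., NaIO4, 2,6-lutidine, dioxane/H2O) gives 4,7-dimethoxy-5-methyl-2-oxo-2H-chromene-8-carbaldehyde F2. Wittig olefination with the ylide from (2-carboxy-1-methylethyl)triphenylphosphonium bromide and NaN(SiMe3)2 (2 equiv) gives (E)-4-(4,7-dimethoxy-5-methyl-2-oxo-2H-chromen-8-yl)-3-methylbut-3-enoic acid F3; either alkene geometry serves. Oxalyl chloride converts it into (E)-4-(4,7-dimethoxy-5-methyl-2-oxo-2H-chromen-8-yl)-3-methylbut-3-enoyl chloride F4, which with Et3N and 18 under the conditions of step 11 gives 22.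

**Step 10.** The unhindered carbon of the parent ynolate may be silylated instead of oxygen, giving a silylketene. Butyllithium may add to the nitrile that is set free, and the volatile, acid-sensitive ynol ether may be lost on isolation. The fallback sets out from 13 and returns at 23. It changes the alkyne partner to an alkyl ynol ether that needs no ynolate silylation. KOC(CH3)3 and trichloroethylene in THF give (E)-1,2-dichlorovinyl tert-butyl ether F5. Treatment with n-BuLi (2.2 equiv, −78 °C) and a methanol quench gives tert-butoxyacetylene F6, which is kept cold. With 13 and Et3N under the conditions of step 11 it gives 8-(4-tert-butoxy-2-hydroxy-6-methylphenyl)-4,7-dimethoxy-5-methyl-2H-chromen-2-one F7. CF3CO2H in CH2Cl2 removes the tert-butyl group and gives 23, so step 12 is replaced.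

**Step 13.** Acylation may compete at C8' between the two hydroxyls, and the hot aqueous hydrolysis may partly cleave the C4 enol ether of unit A. The fallback sets out from 22 and returns at 25. It blocks C8' before the acylation. NBS with catalytic iPr2NH in CH2Cl2 at 0 °C brominates the electron-rich phenol ring of 22 ortho to its free hydroxyl, giving 8-[3-bromo-2-hydroxy-6-methyl-4-(triisopropylsilyloxy)phenyl]-4,7-dimethoxy-5-methyl-2H-chromen-2-one F8. Bu4NF/AcOH gives 8-(3-bromo-2,4-dihydroxy-6-methylphenyl)-4,7-dimethoxy-5-methyl-2H-chromen-2-one F9. Hoesch acetylation as in step 13 can then occur only at C4a' and gives 8-(3-acetyl-5-bromo-4,6-dihydroxy-2-methylphenyl)-4,7-dimethoxy-5-methyl-2H-chromen-2-one F10. Hydrogenolysis (H2, Pd/C, NaOAc, EtOAc) removes the bromine and gives 25.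

**Step 14.** Methoxide at 90 °C may open the lactone of unit A or add at C4 of unit A, and enolisation of a ketone that already carries two phenoxides may be incomplete. The fallback sets out from 25 and returns at 26. It delivers the carbonate carbon intramolecularly at low temperature. Methyl chloroformate and pyridine convert 25 into 8-[3-acetyl-4,6-bis(methoxycarbonyloxy)-2-methylphenyl]-4,7-dimethoxy-5-methyl-2H-chromen-2-one F11. LiN(SiMe3)2 in THF at −78 to 0 °C enolises the ketone, which attacks the neighbouring carbonate (Baker–Venkataraman-type acyl transfer) and lactonises. K2CO3 in methanol at 0 °C then removes the 7'-carbonate and gives 26.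

**Step 15.** Addition of methanol at C4' is slowed by the peri 5'-methyl group, so conversion may stall and long heating in acid may erode the material. The fallback sets out from 26 and returns at 27. It alkylates the 4'-oxide instead of attacking C4'. One equivalent of NaHCO3 deprotonates only the vinylogous acid, and dimethyl sulfate (1.05 equiv, acetone, 25 °C) methylates that anion on oxygen, away from the crowded carbon. The selectivity then rests on the acidity gap between the two hydroxyls; no new compound arises (F0).

## Further compounds

F1 | step 11 | (E)-4,7-dimethoxy-5-methyl-8-(prop-1-enyl)-2H-chromen-2-one | C/C=C/c1c(OC)cc(C)c2c(OC)cc(=O)oc12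
F2 | step 11 | 4,7-dimethoxy-5-methyl-2-oxo-2H-chromene-8-carbaldehyde | O=Cc1c(OC)cc(C)c2c(OC)cc(=O)oc12
F3 | step 11 | (E)-4-(4,7-dimethoxy-5-methyl-2-oxo-2H-chromen-8-yl)-3-methylbut-3-enoic acid | COc1cc(C)c2c(OC)cc(=O)oc2c1/C=C(\C)CC(=O)O
F4 | step 11 | (E)-4-(4,7-dimethoxy-5-methyl-2-oxo-2H-chromen-8-yl)-3-methylbut-3-enoyl chloride | COc1cc(C)c2c(OC)cc(=O)oc2c1/C=C(\C)CC(Cl)=O
F5 | step 10 | (E)-1,2-dichlorovinyl tert-butyl ether | Cl/C=C(/Cl)OC(C)(C)C
F6 | step 10 | tert-butoxyacetylene | C#COC(C)(C)C
F7 | step 10 | 8-(4-tert-butoxy-2-hydroxy-6-methylphenyl)-4,7-dimethoxy-5-methyl-2H-chromen-2-one | COc1cc(C)c2c(OC)cc(=O)oc2c1-c1c(O)cc(OC(C)(C)C)cc1C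
F8 | step 13 | 8-[3-bromo-2-hydroxy-6-methyl-4-(triisopropylsilyloxy)phenyl]-4,7-dimethoxy-5-methyl-2H-chromen-2-one | COc1cc(C)c2c(OC)cc(=O)oc2c1-c1c(O)c(Br)c(O[Si](C(C)C)(C(C)C)C(C)C)cc1C
F9 | step 13 | 8-(3-bromo-2,4-dihydroxy-6-methylphenyl)-4,7-dimethoxy-5-methyl-2H-chromen-2-one | COc1cc(C)c2c(OC)cc(=O)oc2c1-c1c(O)c(Br)c(O)cc1C
F10 | step 13 | 8-(3-acetyl-5-bromo-4,6-dihydroxy-2-methylphenyl)-4,7-dimethoxy-5-methyl-2H-chromen-2-one | COc1cc(C)c2c(OC)cc(=O)oc2c1-c1c(O)c(Br)c(O)c(C(C)=O)c1C
F11 | step 14 | 8-[3-acetyl-4,6-bis(methoxycarbonyloxy)-2-methylphenyl]-4,7-dimethoxy-5-methyl-2H-chromen-2-one | COc1cc(C)c2c(OC)cc(=O)oc2c1-c1c(OC(=O)OC)cc(OC(=O)OC)c(C(C)=O)c1C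
F0 | step 15 | none | none
A1 | alternative 1 | 7'-O-benzyl ether of the target: 8-(7-benzyloxy-4-methoxy-5-methyl-2-oxo-2H-chromen-6-yl)-4,7-dimethoxy-5-methyl-2H-chromen-2-one | COc1cc(C)c2c(OC)cc(=O)oc2c1-c1c(OCc3ccccc3)cc2oc(=O)cc(OC)c2c1C
A2 | alternative 1 | methyl 3-[6-benzyloxy-4-hydroxy-3-(methoxycarbonyl)-2-methylphenyl]-2-hydroxy-4-methoxy-6-methylbenzoate | COC(=O)c1c(C)cc(OC)c(-c2c(OCc3ccccc3)cc(O)c(C(=O)OC)c2C)c1O
A3 | alternative 1 | ketenylidenetriphenylphosphorane | O=C=C=P(c1ccccc1)(c1ccccc1)c1ccccc1
A4 | alternative 2 | methyl 3-[2,4-bis(benzyloxy)-6-methylphenyl]-2,4-dihydroxy-6-methylbenzoate | COC(=O)c1c(C)cc(O)c(-c2c(OCc3ccccc3)cc(OCc3ccccc3)cc2C)c1O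
A5 | alternative 2 | 2-[2,4-bis(benzyloxy)-6-methylphenyl]-1-methoxy-1,3-bis(trimethylsilyloxy)buta-1,3-diene | COC(O[Si](C)(C)C)=C(c1c(OCc2ccccc2)cc(OCc2ccccc2)cc1C)C(=C)O[Si](C)(C)C
A6 | alternative 2 | methyl but-2-ynoate | CC#CC(=O)OC
A7 | alternative 3 | 2-[2,4-bis(benzyloxy)-6-methylphenyl]-5-methyl-3-(triisopropylsilyloxy)phenol | Cc1cc(O)c(-c2c(OCc3ccccc3)cc(OCc3ccccc3)cc2C)c(O[Si](C(C)C)(C(C)C)C(C)C)c1
A8 | alternative 3 | [2,4-bis(benzyloxy)-6-methylphenyl]ethynyl triisopropylsilyl ether | Cc1cc(OCc2ccccc2)cc(OCc2ccccc2)c1C#CO[Si](C(C)C)(C(C)C)C(C)C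
A9 | alternative 3 | 3-methylcyclobut-2-en-1-one | CC1=CC(=O)C1
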